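Numbering: C1 bears the 4-hydroxyphenyl group, C2 and C3 bear the 2,4-dihydroxybenzoyl groups, and C4 is CH. Ring A is C4a–C8a with the 6,7-diol, and ring B is C1–C4 plus C4a and C8a.
Cuts: the seven phenols are masked as methyl ethers and C3–C4 is returned to the dihydro level. Ring B is then opened at C1–C8a and C2–C3 in one operation, C3–C4 falls to an aldol disconnection, and the C2–acyl bond falls to an alkyne acylation.
Enabling feature: C1 and C2, one carrying the aryl group and the other the aroyl group, map onto the alkyne carbons of a 1,3-diarylpropynone. C8a (as C–I), C4a, C4, C3 and the C3 aroyl group map onto an ortho-iodinated dihydrochalcone whose enolisable CH2 is C3, so an aryl–palladium bond and an enolate carbon can add across one alkyne.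
Forward order: all four benzene rings are bought. C3=C4 is made by condensation and then reduced, and the ynone is made separately. Ring B, the only ring formed, closes in step 4, followed by dehydrogenation and sevenfold O-demethylation.
Stereochemistry: the target is achiral. The C3 stereocentre created in step 4 is racemic and vanishes on aromatisation.

Key step: step 4

Remark: the target has seven hydroxyl groups (two on each benzoyl ring, two on ring A, one on the C1 aryl group), so the fully protected naphthalene is a heptamethyl ether. 2-Iodo-4,5-dimethoxybenzaldehyde is taken as a catalogue compound.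

Step 1
Reactants: 1 2-iodo-4,5-dimethoxybenzaldehyde; 2 1-(2,4-dimethoxyphenyl)ethanone
Product: 3 (E)-1-(2,4-dimethoxyphenyl)-3-(2-iodo-4,5-dimethoxyphenyl)prop-2-en-1-one
Conditions: KOH, EtOH, rt
Reagents that add atoms: none
Why: Claisen–Schmidt aldol condensation, in which only 2 can enolise and only 1 offers an aldehyde, and base-induced dehydration should give the conjugated enone in its favoured E geometry.

Step 2
Reactants: 3 (E)-1-(2,4-dimethoxyphenyl)-3-(2-iodo-4,5-dimethoxyphenyl)prop-2-en-1-one
Product: 4 1-(2,4-dimethoxyphenyl)-3-(2-iodo-4,5-dimethoxyphenyl)propan-1-one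
Conditions: [(Ph3P)CuH]6 (0.35 equiv), H2O (5 equiv), degassed toluene, rt
Reagents that add atoms: none
Why: Conjugate reduction with a phosphine-stabilised copper hydride, in which the soft hydride goes only to the beta carbon of the enone, the water present supplies the alpha proton, and aryl iodides, aryl ethers and saturated ketones are left alone at room temperature.

Step 3
Reactants: 5 2,4-dimethoxybenzoyl chloride; 6 1-ethynyl-4-methoxybenzene
Product: 7 1-(2,4-dimethoxyphenyl)-3-(4-methoxyphenyl)prop-2-yn-1-one
Conditions: PdCl2(PPh3)2 (2 mol %), CuI (4 mol %), Et3N (1.2 equiv), THF, rt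
Reagents that add atoms: none
Why: Acyl Sonogashira coupling, in which the acid chloride adds oxidatively to zerovalent palladium, the alkyne is transferred through copper, and reductive elimination gives the ynone at room temperature, where decarbonylation and amine conjugate addition stay slow.

Step 4
Reactants: 4 1-(2,4-dimethoxyphenyl)-3-(2-iodo-4,5-dimethoxyphenyl)propan-1-one; 7 1-(2,4-dimethoxyphenyl)-3-(4-methoxyphenyl)prop-2-yn-1-one (1.3 equiv)
Product: 8 racemic [6,7-dimethoxy-1-(4-methoxyphenyl)-3,4-dihydronaphthalene-2,3-diyl]bis[(2,4-dimethoxyphenyl)methanone]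
Conditions: Pd(OAc)2 (10 mol %), PPh3 (20 mol %), Cs2CO3 (2.5 equiv), dry degassed toluene, 100 °C, argon
Reagents that add atoms: none
Why: Proposed new method: zerovalent palladium formed from Pd(OAc)2 and PPh3 inserts into the C–I bond of 4, the arylpalladium iodide adds syn across the triple bond of 7 so that C8a binds the anisyl-bearing carbon (C1) and palladium rests on the carbon next to the carbonyl (C2), Cs2CO3 removes an alpha proton of the tethered aryl ketone, and the enolate carbon C3 takes the place of iodide on palladium before reductive elimination forms C2–C3. The closest known reactions are the Larock carboannulation of internal alkynes by ortho-iodoaryl malonates, which ends in the same way with a stabilised carbanion, and the intramolecular palladium-catalysed vinylation and arylation of simple ketone enolates with carbonate bases, so the new element is the use of an unactivated ketone as the terminating nucleophile of the intermolecular annulation. Ring B closes as a formal [4+2] annulation through a seven-membered palladacycle (Pd, C2, C1, C8a, C4a, C4, C3) that contracts to the six-membered carbocycle on reductive elimination. The only new stereocentre, C3, has no controlling element, so 8 should be racemic, which does not matter because step 5 makes C3 planar. The step needs the aryl group to go to C1 and the alkyne to insert before any enolate coupling: the first is secured by the conjugate polarity of the ynone, which directs aryl groups to the beta carbon as in the reductive hydroarylation of aryl ynones, and the second by the tether, because C3 and C8a could meet directly only in a strained benzocyclobutene. Sparingly soluble Cs2CO3 in toluene keeps free enolate scarce, so base-induced Michael addition of 4 to 7 should stay slow next to deprotonation of the palladium-bound ketone.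

Step 5
Reactants: 8 racemic [6,7-dimethoxy-1-(4-methoxyphenyl)-3,4-dihydronaphthalene-2,3-diyl]bis[(2,4-dimethoxyphenyl)methanone]
Product: 9 [6,7-dimethoxy-1-(4-methoxyphenyl)naphthalene-2,3-diyl]bis[(2,4-dimethoxyphenyl)methanone]
Conditions: DDQ (1.3 equiv), toluene, 80 °C
Reagents that add atoms: none
Why: DDQ dehydrogenation, in which hydride abstraction from benzylic C4 (cation stabilised by the para C7 methoxy group) and loss of the acidic C3 proton give the naphthalene with aromatisation as driving force, and any double-bond isomers of 8 formed under the basic conditions of step 4 converge on the same product.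

Step 6
Reactants: 9 [6,7-dimethoxy-1-(4-methoxyphenyl)naphthalene-2,3-diyl]bis[(2,4-dimethoxyphenyl)methanone]
Product: 10 [6,7-dihydroxy-1-(4-hydroxyphenyl)naphthalene-2,3-diyl]bis[(2,4-dihydroxyphenyl)methanone] (CNP0304576.0)
Conditions: BBr3 (14 equiv), CH2Cl2, −78 °C to rt; then ice-water, argon
Reagents that add atoms: none
Why: Lewis-acid cleavage of aryl methyl ethers with BBr3, in which each ether oxygen is activated by boron and bromide attacks the methyl group, the two ethers ortho to the ketones are helped by chelation, and aqueous work-up should free all seven phenols without touching the diaryl ketones.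

Compound list
1 | 2-iodo-4,5-dimethoxybenzaldehyde | COc1cc(I)c(C=O)cc1OC | starting material
2 | 1-(2,4-dimethoxyphenyl)ethanone | COc1ccc(C(C)=O)c(OC)c1 | starting material
3 | (E)-1-(2,4-dimethoxyphenyl)-3-(2-iodo-4,5-dimethoxyphenyl)prop-2-en-1-one | COc1ccc(C(=O)/C=C/c2cc(OC)c(OC)cc2I)c(OC)c1 | intermediate
4 | 1-(2,4-dimethoxyphenyl)-3-(2-iodo-4,5-dimethoxyphenyl)propan-1-one | COc1ccc(C(=O)CCc2cc(OC)c(OC)cc2I)c(OC)c1 | intermediate
5 | 2,4-dimethoxybenzoyl chloride | COc1ccc(C(Cl)=O)c(OC)c1 | starting material
6 | 1-ethynyl-4-methoxybenzene | COc1ccc(cc1)C#C | starting material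
7 | 1-(2,4-dimethoxyphenyl)-3-(4-methoxyphenyl)prop-2-yn-1-one | COc1ccc(cc1)C#CC(=O)c1ccc(OC)cc1OC | intermediate
8 | [6,7-dimethoxy-1-(4-methoxyphenyl)-3,4-dihydronaphthalene-2,3-diyl]bis[(2,4-dimethoxyphenyl)methanone], racemic, one enantiomer drawn | COc1ccc(cc1)C1=C(C(=O)c2ccc(OC)cc2OC)[C@H](C(=O)c2ccc(OC)cc2OC)Cc2cc(OC)c(OC)cc21 | intermediate
9 | [6,7-dimethoxy-1-(4-methoxyphenyl)naphthalene-2,3-diyl]bis[(2,4-dimethoxyphenyl)methanone] | COc1ccc(cc1)-c1c(C(=O)c2ccc(OC)cc2OC)c(C(=O)c2ccc(OC)cc2OC)cc2cc(OC)c(OC)cc12 | intermediate
10 | [6,7-dihydroxy-1-(4-hydroxyphenyl)naphthalene-2,3-diyl]bis[(2,4-dihydroxyphenyl)methanone] | O=C(c1ccc(O)cc1O)c1cc2cc(O)c(O)cc2c(-c2ccc(O)cc2)c1C(=O)c1ccc(O)cc1O | target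

Total step count: 6. Longest linear sequence: 5 (steps 1, 2, 4, 5, 6); the ynone branch (step 3) joins at step 4.

Steps most likely to fail

Risk 1 (step 4). Several processes could compete with the annulation:
- conjugate addition of free ketone enolate or of phosphine to the ynone before palladium engages it
- insertion of the alkyne in the reverse sense
- protonation of the vinylpalladium, or a second alkyne insertion, before the ring closes

The fallback builds ring B by carbonyl condensation instead of by palladium, and relies on the two aroyl groups being identical. It sets out from 1 and 2.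
- From 1, a carbonylative Suzuki–Miyaura coupling with 4-methoxyphenylboronic acid (PdCl2(PPh3)2, K2CO3, CO 1 atm, anisole, 80 °C) should give 4,5-dimethoxy-2-(4-methoxybenzoyl)benzaldehyde F1.
- From 2, deprotonation with LiN(iPr)2 and oxidative coupling with CuCl2 (THF/DMF, −78 °C) should give 1,4-bis(2,4-dimethoxyphenyl)butane-1,4-dione F2.
- A double aldol condensation of F1 with F2 (NaOEt, EtOH, reflux) then joins C3–C4 at the aldehyde and C1–C2 at the diaryl ketone, with loss of two molecules of water. This is the reaction type by which phthalaldehydes and 1,2-diaroylethanes give 2,3-diaroylnaphthalenes.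

The fallback comes back to the route at 9, so steps 4 and 5 are bypassed. The symmetry of F2 removes any regiochemical question.

Risk 2 (step 6). Cleavage of the seven ethers may be incomplete, boron may chelate tenaciously to the catechol and the ortho-hydroxy ketones, and the catechol may oxidise in air during work-up. The fallback sets out from 9 and divides the deprotection into two mechanistically different operations.
- BCl3 (CH2Cl2, 0 °C) should remove only the two chelation-activated methoxy groups ortho to the ketones, giving [6,7-dimethoxy-1-(4-methoxyphenyl)naphthalene-2,3-diyl]bis[(2-hydroxy-4-methoxyphenyl)methanone] F3.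
- The five remaining ethers are then cleaved by nucleophilic attack of thiolate at methyl (NaSEt, DMF, 130 °C, argon; acidic work-up), which avoids boron in the catechol-forming stage.

The fallback comes back to the route at 10.

Risk 3 (step 2). The iodine may be lost reductively, or the reduction may run on to the carbonyl group. The fallback sets out from 1 and 2 and makes C3–C4 by enolate alkylation, so no reduction takes place in the presence of an enone.
- NaBH4 (MeOH, 0 °C) should reduce 1 to (2-iodo-4,5-dimethoxyphenyl)methanol F4.
- PBr3 (CH2Cl2, 0 °C) should convert F4 into 1-(bromomethyl)-2-iodo-4,5-dimethoxybenzene F5.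
- Ketone 2 is deprotonated with LiN(iPr)2 (THF, −78 °C, ketone in slight excess to hold back double alkylation) and alkylated with F5.

The fallback comes back to the route at 4, bypassing 3.

Further compounds
F1 | step 4 | 4,5-dimethoxy-2-(4-methoxybenzoyl)benzaldehyde | COc1ccc(cc1)C(=O)c1cc(OC)c(OC)cc1C=O
F2 | step 4 | 1,4-bis(2,4-dimethoxyphenyl)butane-1,4-dione | COc1ccc(C(=O)CCC(=O)c2ccc(OC)cc2OC)c(OC)c1
F3 | step 6 | [6,7-dimethoxy-1-(4-methoxyphenyl)naphthalene-2,3-diyl]bis[(2-hydroxy-4-methoxyphenyl)methanone] | COc1ccc(cc1)-c1c(C(=O)c2ccc(OC)cc2O)c(C(=O)c2ccc(OC)cc2O)cc2cc(OC)c(OC)cc12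
F4 | step 2 | (2-iodo-4,5-dimethoxyphenyl)methanol | COc1cc(I)c(CO)cc1OC
F5 | step 2 | 1-(bromomethyl)-2-iodo-4,5-dimethoxybenzene | COc1cc(I)c(CBr)cc1OC
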